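The coupling partner was my ledger for Friday's flask.

| flask | solid substrate | coupling partner | remark | time |
|---|---|---|---|---|
| ash | 0.050 M | 0.96 equiv | run made earlier |  |
| elm | 0.050 M | 4 equiv | run made earlier |  |
| Saturday's | 0.050 M | 1.50 equiv |  | 2.0 d |
| Monday's | 0.050 M | 0.800 equiv |  | 2.0 d |
| Friday's | 0.050 M | 3.00 equiv |  | 2.0 d |

| run | time / h | bis adduct / % | mono adduct / % |
|---|---|---|---|
| ash | 6.00 | 12.1 | 19.5 |
| ash | 15.0 | 23.3 | 27.7 |
| ash | 20.0 | 24.8 | 27.4 |
| ash | 30.0 | 23.1 | 28.4 |
| ash | 40.0 | 24.2 | 27.3 |
| ash | 50.0 | 25.6 | 28.4 |
| elm | 2.50 | 13.9 | 15.9 |
| elm | 8.00 | 54.7 | 33.1 |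
| elm | 15.0 | 66.5 | 25.4 |
| elm | 20.0 | 70.6 | 21.0 |
| elm | 30.0 | 80.3 | 14.2 |
| elm | 40.0 | 87.3 | 11.3 |
| elm | 50.0 | 90.2 | 6.0 |

(each reading ± 1 percentage point)

* which of these holds the largest part of the solid substrate at the end of Saturday's (bis adduct / solid substrate / other mono adduct / mono adduct)
* which of these holds the largest part of the solid substrate at the end of Monday's (bis adduct / solid substrate / other mono adduct / mono adduct)
* which of these holds the largest part of the solid substrate at the end of Friday's (bis adduct / solid substrate / other mono adduct / mono adduct)
* bis adduct at the end of Friday's, in percent of the solid substrate charged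

- as a solid, counted per litre of solution: solid substrate
- at the start none of the solid substrate is in solution

1. I called whatever part of the solid substrate is not bis adduct the unfinished share. In elm it fell from 33.5% after 15.0 h to 9.80% after 50.0 h.

2. I took each unfinished unit to carry one partner. Free partner is then the charge, minus one, minus bis adduct. In elm that was 2.33 equiv at the first of those readings.

3. Elm's decline, divided by its mean free partner, gave 0.0158 h⁻¹ per equivalent. This is the finishing constant, the pseudo-first-order rate of the unfinished share per equivalent of free partner.

4. For the upper bound, Friday's has less partner than elm, so I put it no further along than elm at that first reading. I then held free partner at 1.33 equiv. Bis adduct ends at most at 83.3%.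

5. For the lower bound, I scaled pace with free partner, which is smaller in Friday's. Friday's then reaches that state by 26.2 h. Each substrate takes two partners, so free partner stays above 1.00 equiv. Bis adduct ends at least at 76.3%.

6. I committed to the middle, 79.8%, so bis adduct outweighs everything else on Friday's.

The forecast gave bis adduct for Saturday's, solid substrate for Monday's, bis adduct for Friday's and 85% bis adduct on Friday's, above my bracket, reasoning “So bis comes mainly through a fast other mono”.

Among the asked species, the flasks gave bis adduct for Saturday's, mono adduct for Monday's and bis adduct for Friday's. Friday's bis adduct was 79.5%, inside my bracket.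

    starting material + coupling partner → mono adduct (k = 5.20 M⁻¹ h⁻¹)
    starting material + coupling partner → other mono adduct (k = 3.90 M⁻¹ h⁻¹)
    coupling partner + mono adduct → bis adduct (k = 0.460 M⁻¹ h⁻¹)
    coupling partner + other mono adduct → bis adduct (k = 19.0 M⁻¹ h⁻¹)
    solid substrate ⇌ starting material, rate k5*(cs5 - [starting material]) while solid is left; crystals form when [starting material] > cs5 (solubility = 37.0 mM, k = 0.310 h⁻¹)
    mono adduct ⇌ isomer of the product (K = 0.380, k = 1.00 h⁻¹)

Friday's ended with 40% of its partner free, which is 1.21 equiv, and the finishing constant turns that into a half-life of 36.3 h for the unfinished share. The neighbour charged with 1.20 equiv ended with 0.11% of its partner free, which is 0.00135 equiv. Halving that neighbour's unfinished share takes at least 0.327 equiv, so I reckoned no half-life for it. That neighbour ended with 34.6% bis adduct and 14.7% starting material.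

Readings and results were generated by integration with constants of no real substance; the scatter is artificial.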